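**Strategy.** The dihydropyran is treated as a cyclic double acetal: C1 and C3 are both aldehyde-level carbons bridged by the ring oxygen O2 (numbering below). The unit O2–C1 is therefore delivered as one reagent, ethyl glyoxylate, whose ester carbon is a traceless handle later exchanged for acetate by oxidative decarboxylation. In one operation an auxiliary-controlled boron aldol joins C1 to C11a, setting C11a against C4a, and the new hydroxyl oxygen O2 closes onto the pendant acetal carbon C3 to give the six-membered ring. The precursor is an acyclic N-acyl oxazolidinone carrying C4a, a diethyl acetal arm and a dienyl chain; the nine-membered ring is closed afterwards by B-alkyl Suzuki coupling at C10–C11.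

Key step: step 6

Numbering (that of the cyclonona[c]pyran core): C1 acetal carbon; O2 ring oxygen; C3 enol-ether CH; C4 enol-ether carbon bearing the side chain; C4a and C11a ring-fusion carbons; C5–C11 the other carbons of the nine-membered ring (C7 carries the methyl group, C11 the exocyclic methylene carbon C19); C12 the side-chain carbinol carbon.

Remark on the chemistry: the facial sense of the (R)-configured phosphoric acid in step 15 is assigned by analogy with aryl and alkenyl aldehydes; if the substrate responds in the opposite sense, the enantiomeric catalyst is taken.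

Step 1
Reactants: 1 but-3-yn-1-ol; 2 vinyl bromide
Product: 4 (3E)-3-methylhexa-3,5-dien-1-ol, via alkenylalane 3 (not isolated)
Conditions: AlMe3, Cp2ZrCl2 (cat.), CH2Cl2, 0 °C to rt; then 2, ZnCl2, Pd(PPh3)4 (cat.), THF, rt; aqueous work-up
Reagents that add atoms: trimethylaluminium C[Al](C)C
Why: Zirconium-catalysed syn-carboalumination puts methyl on the internal and aluminium on the terminal alkyne carbon, and the palladium-catalysed Negishi coupling of the alkenylalane with vinyl bromide keeps the E geometry (no stereocentre is formed).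

Step 2
Reactants: 4 (3E)-3-methylhexa-3,5-dien-1-ol
Product: 5 (3E)-6-bromo-4-methylhexa-1,3-diene
Conditions: CBr4, PPh3, CH2Cl2, 0 °C
Reagents that add atoms: carbon tetrabromide BrC(Br)(Br)Br
Why: Appel bromination converts the primary homoallylic alcohol under neutral conditions that leave the diene untouched.

Step 3
Reactants: 6 4-benzyloxazolidin-2-one (of the handedness that delivers the 3R centre of 12); 7 acryloyl chloride
Product: 8 3-acryloyl-4-benzyloxazolidin-2-one
Conditions: Et3N, LiCl, THF, −20 °C to rt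
Reagents that add atoms: none
Why: N-acylation of the oxazolidinone under mild LiCl/amine conditions should give the acrylimide without touching the auxiliary stereocentre.

Step 4
Reactants: 8 3-acryloyl-4-benzyloxazolidin-2-one; 9 4,4-diethoxybut-1-ene
Product: 10 4-benzyl-3-[(2E)-5,5-diethoxypent-2-enoyl]oxazolidin-2-one
Conditions: second-generation Grubbs catalyst RuCl2(=CHPh)(PCy3)(H2IMes) (5 mol%), CH2Cl2, 40 °C
Reagents that add atoms: none
Why: Olefin cross-metathesis between the electron-poor acrylimide and the terminal olefin should give the hetero-coupled E-enoyl imide selectively.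

Step 5
Reactants: 5 (3E)-6-bromo-4-methylhexa-1,3-diene; 10 4-benzyl-3-[(2E)-5,5-diethoxypent-2-enoyl]oxazolidin-2-one
Product: 12 4-benzyl-3-[(3R,6E)-3-(2,2-diethoxyethyl)-6-methylnona-6,8-dienoyl]oxazolidin-2-one, via Grignard reagent 11 (not isolated)
Conditions: Mg, THF; then CuBr·SMe2 (20 mol%), THF/Me2S, −78 °C; 10, to −20 °C; aq. NH4Cl
Reagents that add atoms: none
Why: Auxiliary-controlled copper-catalysed conjugate addition, in which the Grignard reagent attacks the magnesium-chelated syn-s-cis enoyl imide on the face opposite the benzyl group, sets C4a (3R in 12, with the auxiliary of the appropriate handedness).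

Step 6
Reactants: 12 4-benzyl-3-[(3R,6E)-3-(2,2-diethoxyethyl)-6-methylnona-6,8-dienoyl]oxazolidin-2-one; 13 ethyl glyoxylate (freshly distilled)
Product: 15 ethyl (2S,3S,4R)-3-(4-benzyl-2-oxooxazolidine-3-carbonyl)-6-ethoxy-4-[(3E)-3-methylhexa-3,5-dien-1-yl]tetrahydro-2H-pyran-2-carboxylate (both C6 anomers), via aldol adduct 14 (not isolated)
Conditions: Bu2BOTf, i-Pr2NEt, CH2Cl2, −78 to 0 °C; 13, −78 °C; then EtOH, pyridinium p-toluenesulfonate, 0 °C to rt
Reagents that add atoms: none
Why: The Z-boron enolate of 12 adds to ethyl glyoxylate through a Zimmerman–Traxler chair (Evans syn-aldol) to form C1–C11a, and on ethanolysis under mild acid the freed hydroxyl oxygen O2 attacks the oxocarbenium ion generated from the diethyl acetal at C3 (transacetalisation), closing the tetrahydropyran. The closest known reaction types are auxiliary-controlled boron aldol additions to glyoxylates and acid-catalysed formation of 2-alkoxytetrahydropyrans from δ-hydroxy acetals. The only ring closed is the six-membered ring, by 6-exo-trig attack of O2 on the C3 oxocarbenium ion. C11a is controlled by the benzyl group of the auxiliary, which blocks one face of the enolate in the dipole-minimised chair, so with the enantiomer chosen the new C11a–C1 bond ends up trans to the C4a side chain as the trans ring fusion requires; C1 follows from the chair (syn) and C3 forms as an anomeric mixture, and both are erased or reset later (steps 11 and 13). The step needs the enolate to react with the aldehyde and not with the acetal, which the high electrophilicity of glyoxylate at −78 °C secures, and it needs auxiliary control to override the C4a stereocentre, which the rigid boron chair normally ensures.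

Step 7
Reactants: 15 ethyl (2S,3S,4R)-3-(4-benzyl-2-oxooxazolidine-3-carbonyl)-6-ethoxy-4-[(3E)-3-methylhexa-3,5-dien-1-yl]tetrahydro-2H-pyran-2-carboxylate
Product: 16 ethyl (2S,3S,4R)-6-ethoxy-3-[(ethylsulfanyl)carbonyl]-4-[(3E)-3-methylhexa-3,5-dien-1-yl]tetrahydro-2H-pyran-2-carboxylate
Conditions: EtSH, n-BuLi, THF, 0 °C
Reagents that add atoms: ethanethiol CCS
Why: Lithium ethanethiolate transacylates the imide at its exocyclic carbonyl (auxiliary removal) while the less electrophilic ethyl ester and the acetal should stay intact.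

Step 8
Reactants: 16 ethyl (2S,3S,4R)-6-ethoxy-3-[(ethylsulfanyl)carbonyl]-4-[(3E)-3-methylhexa-3,5-dien-1-yl]tetrahydro-2H-pyran-2-carboxylate
Product: 17 ethyl (2S,3S,4R)-3-acetyl-6-ethoxy-4-[(3E)-3-methylhexa-3,5-dien-1-yl]tetrahydro-2H-pyran-2-carboxylate
Conditions: MeZnI, PdCl2(PPh3)2 (5 mol%), toluene/THF, rt
Reagents that add atoms: methylzinc iodide C[Zn]I
Why: Fukuyama coupling (palladium-catalysed acyl substitution of a thioester by an organozinc) stops at the ketone and tolerates the ester, acetal and diene under neutral conditions that do not epimerise C11a.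

Step 9
Reactants: 17 ethyl (2S,3S,4R)-3-acetyl-6-ethoxy-4-[(3E)-3-methylhexa-3,5-dien-1-yl]tetrahydro-2H-pyran-2-carboxylate
Product: 18 ethyl (2S,3S,4R)-6-ethoxy-4-[(3E)-3-methylhexa-3,5-dien-1-yl]-3-[1-(trifluoromethylsulfonyloxy)vinyl]tetrahydro-2H-pyran-2-carboxylate
Conditions: KN(SiMe3)2, THF, −78 °C; then PhNTf2, −78 to 0 °C
Reagents that add atoms: N-phenylbis(trifluoromethanesulfonimide) O=S(=O)(N(c1ccccc1)S(=O)(=O)C(F)(F)F)C(F)(F)F
Why: Kinetic deprotonation of the methyl ketone at the methyl group and O-triflation of the enolate should give the 1,1-disubstituted enol triflate, whose CH2 carbon becomes C19.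

Step 10
Reactants: 18 ethyl (2S,3S,4R)-6-ethoxy-4-[(3E)-3-methylhexa-3,5-dien-1-yl]-3-[1-(trifluoromethylsulfonyloxy)vinyl]tetrahydro-2H-pyran-2-carboxylate
Product: 20 ethyl (1S,4aR,7E,11aR)-3-ethoxy-7-methyl-11-methylidene-1,3,4,4a,5,6,9,10,11,11a-decahydrocyclonona[c]pyran-1-carboxylate (both C3 anomers), via alkylborane 19 (not isolated)
Conditions: 9-BBN, THF, 0 °C to rt; then slow addition to PdCl2(dppf) (20 mol%), AsPh3, K3PO4, DMF/THF/H2O, high dilution, rt to 40 °C
Reagents that add atoms: none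
Why: 9-BBN hydroborates only the terminal CH2 of the 4,4-disubstituted diene to the homoallylic borane, and intramolecular B-alkyl Suzuki–Miyaura coupling with the enol triflate closes the nine-membered ring at C10–C11, creating the exocyclic methylene and leaving the E-olefin and the C4a/C11a stereocentres untouched.

Step 11
Reactants: 20 ethyl (1S,4aR,7E,11aR)-3-ethoxy-7-methyl-11-methylidene-1,3,4,4a,5,6,9,10,11,11a-decahydrocyclonona[c]pyran-1-carboxylate
Product: 23 ethyl (1S,4aS,7E,11aR)-4-formyl-7-methyl-11-methylidene-1,4a,5,6,9,10,11,11a-octahydrocyclonona[c]pyran-1-carboxylate, via enol ether 21 (not isolated), via iminium chloride 22 (not isolated)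
Conditions: POCl3, DMF, ClCH2CH2Cl, 0 °C to rt; then aq. NaOAc
Reagents that add atoms: N,N-dimethylformamide CN(C)C=O; water O
Why: Vilsmeier–Haack formylation of an acetal, in which the chloroiminium reagent converts the cyclic acetal into the C3=C4 enol ether and formylates its nucleophilic carbon C4, gives the push–pull aldehyde after hydrolysis, and both C3 anomers converge on the same product.

Step 12
Reactants: 23 ethyl (1S,4aS,7E,11aR)-4-formyl-7-methyl-11-methylidene-1,4a,5,6,9,10,11,11a-octahydrocyclonona[c]pyran-1-carboxylate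
Product: 24 (1S,4aS,7E,11aR)-4-formyl-7-methyl-11-methylidene-1,4a,5,6,9,10,11,11a-octahydrocyclonona[c]pyran-1-carboxylic acid
Conditions: Me3SnOH, ClCH2CH2Cl, 70 °C; then dilute aq. HCl
Reagents that add atoms: trimethyltin hydroxide C[Sn](C)(C)O
Why: Trimethyltin hydroxide cleaves the activated α-alkoxy ethyl ester under nearly neutral conditions, which should spare the hydroxide-sensitive vinylogous formate.

Step 13
Reactants: 24 (1S,4aS,7E,11aR)-4-formyl-7-methyl-11-methylidene-1,4a,5,6,9,10,11,11a-octahydrocyclonona[c]pyran-1-carboxylic acid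
Product: 25 (1R,4aS,7E,11aR)-4-formyl-7-methyl-11-methylidene-1,4a,5,6,9,10,11,11a-octahydrocyclonona[c]pyran-1-yl acetate
Conditions: Pb(OAc)4, pyridine, benzene, 0 °C to rt
Reagents that add atoms: lead tetraacetate CC(=O)O[Pb](OC(C)=O)(OC(C)=O)OC(C)=O
Why: Oxidative decarboxylation of the α-alkoxy acid by tetravalent lead (Kochi-type) gives the C1 oxocarbenium ion, which acetate should capture trans to the C11a substituent (axial, anomerically favoured), so the 1R configuration is set whatever the configuration of the acid.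

Step 14
Reactants: 25 (1R,4aS,7E,11aR)-4-formyl-7-methyl-11-methylidene-1,4a,5,6,9,10,11,11a-octahydrocyclonona[c]pyran-1-yl acetate
Product: 26 (1R,4aS,7S,8S,11aR)-7,8-epoxy-4-formyl-7-methyl-11-methylidene-1,4a,5,6,7,8,9,10,11,11a-decahydrocyclonona[c]pyran-1-yl acetate
Conditions: mCPBA, NaHCO3, CH2Cl2, −20 to 0 °C
Reagents that add atoms: 3-chloroperbenzoic acid OOC(=O)c1cccc(Cl)c1
Why: Prilezhaev epoxidation should take the strained E-trisubstituted C7=C8 olefin before the 1,1-disubstituted olefin and the formyl-deactivated enol ether, from its exposed outer face as in the epoxidation of β-caryophyllene, which corresponds to the (7S,8S)-epoxide.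

Step 15
Reactants: 26 (1R,4aS,7S,8S,11aR)-7,8-epoxy-4-formyl-7-methyl-11-methylidene-1,4a,5,6,7,8,9,10,11,11a-decahydrocyclonona[c]pyran-1-yl acetate
Product: 28 (1R,4aS,7S,8S,11aR)-7,8-epoxy-4-[(1R)-1-hydroxybut-3-en-1-yl]-7-methyl-11-methylidene-1,4a,5,6,7,8,9,10,11,11a-decahydrocyclonona[c]pyran-1-yl acetate, via pinacol borate 27 (not isolated)
Conditions: allylboronic acid pinacol ester, (R)-3,3'-bis(2,4,6-triisopropylphenyl)-1,1'-binaphthyl-2,2'-diyl hydrogen phosphate (5 mol%), toluene, −30 °C; then aq. NaHCO3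
Reagents that add atoms: allylboronic acid pinacol ester C=CCB1OC(C)(C)C(C)(C)O1
Why: Chiral phosphoric acid-catalysed allylboration proceeds through a closed chair transition state in which the catalyst selects the aldehyde face, which should set C12 as R without acid or base strong enough to harm the epoxide or the anomeric acetate.

Step 16
Reactants: 28 (1R,4aS,7S,8S,11aR)-7,8-epoxy-4-[(1R)-1-hydroxybut-3-en-1-yl]-7-methyl-11-methylidene-1,4a,5,6,7,8,9,10,11,11a-decahydrocyclonona[c]pyran-1-yl acetate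
Product: 29 (1R)-1-[(1R,4aS,7S,8S,11aR)-1-acetoxy-7,8-epoxy-7-methyl-11-methylidene-1,4a,5,6,7,8,9,10,11,11a-decahydrocyclonona[c]pyran-4-yl]but-3-en-1-yl acetate
Conditions: Ac2O, pyridine, DMAP (cat.), CH2Cl2, 0 °C
Reagents that add atoms: acetic anhydride CC(=O)OC(C)=O
Why: DMAP-catalysed acetylation of the secondary alcohol is a standard acyl transfer that retains the C12 configuration.

Step 17
Reactants: 29 (1R)-1-[(1R,4aS,7S,8S,11aR)-1-acetoxy-7,8-epoxy-7-methyl-11-methylidene-1,4a,5,6,7,8,9,10,11,11a-decahydrocyclonona[c]pyran-4-yl]but-3-en-1-yl acetate; 30 methyl methacrylate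
Product: 31 methyl (2E,5R)-5-acetoxy-5-[(1R,4aS,7S,8S,11aR)-1-acetoxy-7,8-epoxy-7-methyl-11-methylidene-1,4a,5,6,7,8,9,10,11,11a-decahydrocyclonona[c]pyran-4-yl]-2-methylpent-2-enoate (CNP0184381.4)
Conditions: 30 (excess), second-generation Grubbs catalyst RuCl2(=CHPh)(PCy3)(H2IMes) (5 mol%), CH2Cl2, 40 °C
Reagents that add atoms: none
Why: Olefin cross-metathesis of the terminal olefin with methyl methacrylate should give the E-trisubstituted enoate, while the 1,1-disubstituted olefin, the trisubstituted enol ether and the epoxide are inert to the catalyst.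

**Compound list**

1 | but-3-yn-1-ol | C#CCCO | starting material
2 | vinyl bromide | C=CBr | starting material
3 | (E)-alkenylalane, dimethyl[(1E)-4-(dimethylalumanyloxy)-2-methylbut-1-en-1-yl]alumane | C[Al](C)/C=C(\C)CCO[Al](C)C | intermediate (not isolated)
4 | (3E)-3-methylhexa-3,5-dien-1-ol | C=C/C=C(\C)CCO | intermediate
5 | (3E)-6-bromo-4-methylhexa-1,3-diene | C=C/C=C(\C)CCBr | intermediate
6 | 4-benzyloxazolidin-2-one (one enantiomer; the auxiliary is named and drawn without its stereodescriptor throughout) | O=C1NC(Cc2ccccc2)CO1 | starting material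
7 | acryloyl chloride | C=CC(=O)Cl | starting material
8 | 3-acryloyl-4-benzyloxazolidin-2-one | C=CC(=O)N1C(Cc2ccccc2)COC1=O | intermediate
9 | 4,4-diethoxybut-1-ene | C=CCC(OCC)OCC | starting material
10 | 4-benzyl-3-[(2E)-5,5-diethoxypent-2-enoyl]oxazolidin-2-one | CCOC(C/C=C/C(=O)N1C(Cc2ccccc2)COC1=O)OCC | intermediate
11 | [(3E)-3-methylhexa-3,5-dien-1-yl]magnesium bromide | C=C/C=C(\C)CC[Mg]Br | intermediate (not isolated)
12 | 4-benzyl-3-[(3R,6E)-3-(2,2-diethoxyethyl)-6-methylnona-6,8-dienoyl]oxazolidin-2-one | C=C/C=C(\C)CC[C@@H](CC(=O)N1C(Cc2ccccc2)COC1=O)CC(OCC)OCC | intermediate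
13 | ethyl glyoxylate | CCOC(=O)C=O | starting material
14 | ethyl (2S,3S,4R,7E)-3-(4-benzyl-2-oxooxazolidine-3-carbonyl)-4-(2,2-diethoxyethyl)-2-hydroxy-7-methyldeca-7,9-dienoate (syn-aldol adduct, formed as its dibutylboron aldolate) | CCOC(=O)[C@@H](O)[C@@H](C(=O)N1C(Cc2ccccc2)COC1=O)[C@@H](CC(OCC)OCC)CC/C(C)=C/C=C | intermediate (not isolated)
15 | ethyl (2S,3S,4R)-3-(4-benzyl-2-oxooxazolidine-3-carbonyl)-6-ethoxy-4-[(3E)-3-methylhexa-3,5-dien-1-yl]tetrahydro-2H-pyran-2-carboxylate, both C6 anomers | CCOC(=O)[C@H]1OC(OCC)C[C@@H](CC/C(C)=C/C=C)[C@@H]1C(=O)N1C(Cc2ccccc2)COC1=O | intermediate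
16 | ethyl (2S,3S,4R)-6-ethoxy-3-[(ethylsulfanyl)carbonyl]-4-[(3E)-3-methylhexa-3,5-dien-1-yl]tetrahydro-2H-pyran-2-carboxylate | CCOC(=O)[C@H]1OC(OCC)C[C@@H](CC/C(C)=C/C=C)[C@@H]1C(=O)SCC | intermediate
17 | ethyl (2S,3S,4R)-3-acetyl-6-ethoxy-4-[(3E)-3-methylhexa-3,5-dien-1-yl]tetrahydro-2H-pyran-2-carboxylate | CCOC(=O)[C@H]1OC(OCC)C[C@@H](CC/C(C)=C/C=C)[C@@H]1C(C)=O | intermediate
18 | ethyl (2S,3S,4R)-6-ethoxy-4-[(3E)-3-methylhexa-3,5-dien-1-yl]-3-[1-(trifluoromethylsulfonyloxy)vinyl]tetrahydro-2H-pyran-2-carboxylate | CCOC(=O)[C@H]1OC(OCC)C[C@@H](CC/C(C)=C/C=C)[C@@H]1C(=C)OS(=O)(=O)C(F)(F)F | intermediate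
19 | ethyl (2S,3S,4R)-4-[(3E)-6-(9-borabicyclo[3.3.1]nonan-9-yl)-3-methylhex-3-en-1-yl]-6-ethoxy-3-[1-(trifluoromethylsulfonyloxy)vinyl]tetrahydro-2H-pyran-2-carboxylate | CCOC(=O)[C@H]1OC(OCC)C[C@@H](CC/C(C)=C/CCB2C3CCCC2CCC3)[C@@H]1C(=C)OS(=O)(=O)C(F)(F)F | intermediate (not isolated)
20 | ethyl (1S,4aR,7E,11aR)-3-ethoxy-7-methyl-11-methylidene-1,3,4,4a,5,6,9,10,11,11a-decahydrocyclonona[c]pyran-1-carboxylate, trans-fused, both C3 anomers | CCOC(=O)[C@H]1OC(OCC)C[C@H]2CC/C(C)=C/CCC(=C)[C@H]12 | intermediate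
21 | ethyl (7E)-7-methyl-11-methylidene-1,4a,5,6,9,10,11,11a-octahydrocyclonona[c]pyran-1-carboxylate, configuration at C1, C4a and C11a as in 20 | CCOC(=O)[C@H]1OC=C[C@H]2CC/C(C)=C/CCC(=C)[C@H]12 | intermediate (not isolated)
22 | N,N-dimethyliminium chloride of aldehyde 23 (C4–CH=NMe2+ Cl−) | CCOC(=O)[C@H]1OC=C(C=[N+](C)C)[C@H]2CC/C(C)=C/CCC(=C)[C@H]12.[Cl-] | intermediate (not isolated)
23 | ethyl (1S,4aS,7E,11aR)-4-formyl-7-methyl-11-methylidene-1,4a,5,6,9,10,11,11a-octahydrocyclonona[c]pyran-1-carboxylate | CCOC(=O)[C@H]1OC=C(C=O)[C@H]2CC/C(C)=C/CCC(=C)[C@H]12 | intermediate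
24 | (1S,4aS,7E,11aR)-4-formyl-7-methyl-11-methylidene-1,4a,5,6,9,10,11,11a-octahydrocyclonona[c]pyran-1-carboxylic acid | OC(=O)[C@H]1OC=C(C=O)[C@H]2CC/C(C)=C/CCC(=C)[C@H]12 | intermediate
25 | (1R,4aS,7E,11aR)-4-formyl-7-methyl-11-methylidene-1,4a,5,6,9,10,11,11a-octahydrocyclonona[c]pyran-1-yl acetate | CC(=O)O[C@H]1OC=C(C=O)[C@H]2CC/C(C)=C/CCC(=C)[C@H]12 | intermediate
26 | (1R,4aS,7S,8S,11aR)-7,8-epoxy-4-formyl-7-methyl-11-methylidene-1,4a,5,6,7,8,9,10,11,11a-decahydrocyclonona[c]pyran-1-yl acetate | CC(=O)O[C@H]1OC=C(C=O)[C@H]2CC[C@]3(C)O[C@H]3CCC(=C)[C@H]12 | intermediate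
27 | pinacol borate of alcohol 28 (C12–O–B(pin)) | CC(=O)O[C@H]1OC=C([C@@H](CC=C)OB4OC(C)(C)C(C)(C)O4)[C@H]2CC[C@]3(C)O[C@H]3CCC(=C)[C@H]12 | intermediate (not isolated)
28 | (1R,4aS,7S,8S,11aR)-7,8-epoxy-4-[(1R)-1-hydroxybut-3-en-1-yl]-7-methyl-11-methylidene-1,4a,5,6,7,8,9,10,11,11a-decahydrocyclonona[c]pyran-1-yl acetate | CC(=O)O[C@H]1OC=C([C@@H](CC=C)O)[C@H]2CC[C@]3(C)O[C@H]3CCC(=C)[C@H]12 | intermediate
29 | (1R)-1-[(1R,4aS,7S,8S,11aR)-1-acetoxy-7,8-epoxy-7-methyl-11-methylidene-1,4a,5,6,7,8,9,10,11,11a-decahydrocyclonona[c]pyran-4-yl]but-3-en-1-yl acetate | CC(=O)O[C@H]1OC=C([C@@H](CC=C)OC(C)=O)[C@H]2CC[C@]3(C)O[C@H]3CCC(=C)[C@H]12 | intermediate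
30 | methyl methacrylate | C=C(C)C(=O)OC | starting material
31 | methyl (2E,5R)-5-acetoxy-5-[(1R,4aS,7S,8S,11aR)-1-acetoxy-7,8-epoxy-7-methyl-11-methylidene-1,4a,5,6,7,8,9,10,11,11a-decahydrocyclonona[c]pyran-4-yl]-2-methylpent-2-enoate (CNP0184381.4) | C=C1CC[C@@H]2O[C@@]2(C)CC[C@@H]2C([C@@H](C/C=C(\C)C(=O)OC)OC(C)=O)=CO[C@H](OC(C)=O)[C@@H]12 | target

**Step count and risks**

Total: 17 steps. Longest linear sequence: 15 steps (steps 1, 2 and 5–17 from but-3-yn-1-ol; equally steps 3–17 from the oxazolidinone).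

Most likely to fail:

Step 10. The alkylborane may be lost to intermolecular coupling or protodeboronation before the strained nine-membered ring closes. The fallback sets out from 18 and comes back at 20, and replaces the cross-coupling by a carbonyl addition. Compound 18 is hydroborated with 9-BBN and oxidised with NaBO3 to the primary alcohol F1, and Dess–Martin periodinane gives the β,γ-unsaturated aldehyde F2. An intramolecular Nozaki–Hiyama–Kishi reaction of the enol triflate with the aldehyde (CrCl2, NiCl2 catalytic, DMF, high dilution) closes the ring as the cyclic allylic alcohol F3, a C10 epimer mixture. Methyl chloroformate and pyridine give the allylic methyl carbonate F4. Palladium-catalysed formate reduction (Pd(OAc)2, PBu3, HCO2NH4), which delivers hydride to the more substituted allyl terminus and so keeps the exocyclic methylene, returns 20.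

Step 11. Acid set free during the formylation may trigger transannular cyclisation or isomerisation of the E-cyclononene and the exocyclic olefin. The fallback sets out from 20 and comes back at 23, and uses a buffered two-stage route with a different electrophile. Elimination of ethanol with TMSOTf and i-Pr2NEt gives enol ether 21, now isolated. Addition of the enol ether to triethyl orthoformate (ZnCl2 catalytic, CH2Cl2, low temperature) gives the 3-ethoxy-4-(diethoxymethyl) acetal F5. Pyridinium p-toluenesulfonate in wet acetone hydrolyses the exocyclic acetal and eliminates ethanol across C3–C4 to return 23.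

Step 13. Tetravalent lead may oxidise the strained olefins in competition with decarboxylation, or acetate capture at C1 may be unselective. The fallback sets out from 24 and comes back at 25, and is non-oxidative. Diphenylphosphoryl azide and Et3N in toluene give the acyl azide F6, which on warming undergoes Curtius rearrangement with retention to the isocyanate F7. Aqueous acetic acid in THF hydrolyses it through the carbamic acid and the hemiaminal to the lactol F8. Ac2O, pyridine and DMAP acetylate the anomeric hydroxyl, the anomers equilibrating through the open form, to give 25.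

**Further compounds**

F1 | step 10 | ethyl (2S,3S,4R)-6-ethoxy-4-[(3E)-6-hydroxy-3-methylhex-3-en-1-yl]-3-[1-(trifluoromethylsulfonyloxy)vinyl]tetrahydro-2H-pyran-2-carboxylate | CCOC(=O)[C@H]1OC(OCC)C[C@@H](CC/C(C)=C/CCO)[C@@H]1C(=C)OS(=O)(=O)C(F)(F)F
F2 | step 10 | ethyl (2S,3S,4R)-6-ethoxy-4-[(3E)-3-methyl-6-oxohex-3-en-1-yl]-3-[1-(trifluoromethylsulfonyloxy)vinyl]tetrahydro-2H-pyran-2-carboxylate | CCOC(=O)[C@H]1OC(OCC)C[C@@H](CC/C(C)=C/CC=O)[C@@H]1C(=C)OS(=O)(=O)C(F)(F)F
F3 | step 10 | ethyl (1S,4aR,7E,11aR)-3-ethoxy-10-hydroxy-7-methyl-11-methylidene-1,3,4,4a,5,6,9,10,11,11a-decahydrocyclonona[c]pyran-1-carboxylate (C10 epimers) | CCOC(=O)[C@H]1OC(OCC)C[C@H]2CC/C(C)=C/CC(O)C(=C)[C@H]12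
F4 | step 10 | ethyl (1S,4aR,7E,11aR)-3-ethoxy-10-(methoxycarbonyloxy)-7-methyl-11-methylidene-1,3,4,4a,5,6,9,10,11,11a-decahydrocyclonona[c]pyran-1-carboxylate | CCOC(=O)[C@H]1OC(OCC)C[C@H]2CC/C(C)=C/CC(OC(=O)OC)C(=C)[C@H]12
F5 | step 11 | ethyl (1S,4aS,7E,11aR)-4-(diethoxymethyl)-3-ethoxy-7-methyl-11-methylidene-1,3,4,4a,5,6,9,10,11,11a-decahydrocyclonona[c]pyran-1-carboxylate (C3/C4 isomer mixture) | CCOC(=O)[C@H]1OC(OCC)C(C(OCC)OCC)[C@H]2CC/C(C)=C/CCC(=C)[C@H]12
F6 | step 13 | (1S,4aS,7E,11aR)-4-formyl-7-methyl-11-methylidene-1,4a,5,6,9,10,11,11a-octahydrocyclonona[c]pyran-1-carbonyl azide | [N-]=[N+]=NC(=O)[C@H]1OC=C(C=O)[C@H]2CC/C(C)=C/CCC(=C)[C@H]12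
F7 | step 13 | 1-isocyanato derivative, (4aS,7E,11aR)-1-isocyanato-7-methyl-11-methylidene-1,4a,5,6,9,10,11,11a-octahydrocyclonona[c]pyran-4-carbaldehyde, C1 configuration retained from 24 | O=C=N[C@H]1OC=C(C=O)[C@H]2CC/C(C)=C/CCC(=C)[C@H]12
F8 | step 13 | (4aS,7E,11aR)-1-hydroxy-7-methyl-11-methylidene-1,4a,5,6,9,10,11,11a-octahydrocyclonona[c]pyran-4-carbaldehyde (lactol, both anomers) | OC1OC=C(C=O)[C@H]2CC/C(C)=C/CCC(=C)[C@H]12
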